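The route rests on disconnecting both quinone rings at once by a twofold Dötz benzannulation. In each ring the C1 carbonyl carbon lies between C2, which carries the succinate carbon, and C6, which carries geranyl, while C3 and C5 are CH and C4 is oxygenated; a terminal alkyne, CO and a β-geranyl alkenyl(methoxy)carbene complex of zerovalent chromium deliver exactly this pattern. One operation therefore forms six C–C bonds and both carbocycles, as 4-methoxyphenols, without touching the two stereocentres. The precursor is a meso 3,4-bis(silyloxymethyl)hexa-1,5-diyne, whose configuration comes from a cis-fused cyclobutene anhydride; the ester carbons are oxidised afterwards and the quinones are unmasked last.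

Key step: step 8

Remarks on the chemistry
- The target SMILES encodes the (2R,3S), i.e. meso, succinate. This relation is taken from the cis ring fusion of 1 and is only carried through, so no base equilibration of the diester is planned (it would scramble the relation, not secure it).
- Compound 1 is assumed to be a catalogue compound; its SMILES is written with the cis ring fusion made explicit.
- Ring numbering used below: C1 = CO-derived carbon (C–OH, later C1=O), C2 = carbon bearing the succinate carbon, C3 = CH, C4 = C–OMe (later C4=O), C5 = CH, C6 = carbon bearing geranyl.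
- In SMILES the η5-cyclopentadienyl ligands are drawn σ-bonded and the η6-arene Cr(CO)3 units as dot-separated parts.

Step 1
Reactants: 1 cis-cyclobut-3-ene-1,2-dicarboxylic anhydride
Product: 2 cis-3,4-bis(hydroxymethyl)cyclobutene
Conditions: LiAlH4, THF, 0 °C → reflux; H2O/aq NaOH work-up
Reagents that add atoms: none
Why: LiAlH4 reduction of a cyclic anhydride to the 1,4-diol touches neither stereocentre, so the cis relation of 1 (later the meso relation) is carried over.

Step 2
Reactants: 2 cis-3,4-bis(hydroxymethyl)cyclobutene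
Product: 3 cis-3,4-bis[(tert-butyldimethylsilyloxy)methyl]cyclobutene
Conditions: TBSCl, imidazole, DMF, rt
Reagents that add atoms: tert-butyldimethylsilyl chloride, CC(C)(C)[Si](C)(C)Cl
Why: Imidazole-promoted silylation of two primary alcohols gives ethers that survive ozone, K2CO3/MeOH and the neutral benzannulation and leave later with fluoride.

Step 3
Reactants: 3 cis-3,4-bis[(tert-butyldimethylsilyloxy)methyl]cyclobutene
Product: 5 meso-2,3-bis[(tert-butyldimethylsilyloxy)methyl]butanedial, via ozonide 4 (not isolated)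
Conditions: O3, CH2Cl2, −78 °C; then PPh3, −78 °C → rt; crude product used at once
Reagents that add atoms: ozone, [O-][O+]=O
Why: Ozonolysis of the only C=C bond with reductive cleavage of the ozonide by PPh3 gives both aldehydes under neutral, aprotic conditions, so the two α-stereocentres (cis in the ring, hence meso in the chain) should not enolise.

Step 4
Reactants: 5 meso-2,3-bis[(tert-butyldimethylsilyloxy)methyl]butanedial
Product: 6 meso-3,4-bis[(tert-butyldimethylsilyloxy)methyl]hexa-1,5-diyne
Conditions: dimethyl (1-diazo-2-oxopropyl)phosphonate (2.6 equiv), K2CO3 (4 equiv), MeOH, 0 °C → rt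
Reagents that add atoms: dimethyl (1-diazo-2-oxopropyl)phosphonate, CC(=O)C(=[N+]=[N-])P(=O)(OC)OC
Why: The Ohira–Bestmann variant of the Seyferth–Gilbert homologation turns each CHO into C≡CH (olefination to a diazoalkene, then 1,2-hydrogen shift of the alkylidene carbene) under conditions mild enough for α-branched aldehydes, so the meso relation should be kept.

Step 5
Reactants: 7 geranyl bromide
Product: 8 (E)-5,9-dimethyldeca-4,8-dien-1-yne
Conditions: HC≡CMgBr (1.5 equiv), CuCl (10 mol%), THF, 0 °C → rt
Reagents that add atoms: ethynylmagnesium bromide, C#C[Mg]Br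
Why: Copper-catalysed SN2 coupling of an alkynyl Grignard reagent with a primary allylic bromide occurs at the primary carbon, not at the fully substituted γ-carbon, which keeps the E-olefin and gives the skipped enyne.

Step 6
Reactants: 8 (E)-5,9-dimethyldeca-4,8-dien-1-yne
Product: 10 (1E,4E)-1-iodo-5,9-dimethyldeca-1,4,8-triene, via alkenylzirconocene chloride 9 (not isolated)
Conditions: Cp2Zr(H)Cl (1.2 equiv), THF, rt, dark; then I2, 0 °C
Reagents that add atoms: iodine, II
Why: Hydrozirconation of a terminal alkyne is a syn, anti-Markovnikov addition that leaves trisubstituted alkenes alone, and iodinolysis of the C–Zr bond goes with retention, which fixes the 1E geometry.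

Step 7
Reactants: 10 (1E,4E)-1-iodo-5,9-dimethyldeca-1,4,8-triene; 11 chromium hexacarbonyl
Product: 14 pentacarbonyl[(2E,5E)-1-methoxy-6,10-dimethylundeca-2,5,9-trien-1-ylidene]chromium, via alkenyllithium 12 (not isolated), via lithium acylchromate 13 (not isolated)
Conditions: t-BuLi (2 equiv), Et2O, −78 °C; Cr(CO)6, Et2O, −78 °C → rt; evaporate; Me3OBF4, CH2Cl2, 0 °C
Reagents that add atoms: trimethyloxonium tetrafluoroborate, C[O+](C)C.F[B-](F)(F)F
Why: This is the Fischer carbene synthesis, in which iodine–lithium exchange with retention gives the alkenyllithium, addition to a CO ligand gives the acylchromate and O-methylation gives the neutral complex; no base is present after methylation, so the doubly allylic CH2 should not isomerise.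

Step 8
Reactants: 6 meso-3,4-bis[(tert-butyldimethylsilyloxy)methyl]hexa-1,5-diyne; 14 pentacarbonyl[(2E,5E)-1-methoxy-6,10-dimethylundeca-2,5,9-trien-1-ylidene]chromium (two equivalents incorporated)
Product: 16 meso-6,6'-[1,4-bis(tert-butyldimethylsilyloxy)butane-2,3-diyl]bis(2-geranyl-4-methoxyphenol), via bis(tricarbonylchromium) arene complex 15 (not isolated)
Conditions: 14 (2.6 equiv), THF (0.1 M), 50 °C, Ar; then air, rt
Reagents that add atoms: none
Why: Thermal loss of one CO from 14 lets a terminal alkyne of 6 coordinate and insert into the Cr=C bond with its CH terminus bonded to the carbene carbon (C3–C4), CO insertion then gives a chromium-bound dienylketene (C1–C2), and 6π-electrocyclisation of the ketene carbon onto the geranyl-bearing β-carbon (C1–C6) followed by tautomerisation gives the 4-methoxyphenol, first as its Cr(CO)3 complex 15, from which air releases 16. The closest known reaction is the Dötz benzannulation of β-substituted alkenyl(methoxy)carbene complexes of zerovalent chromium with terminal alkyl alkynes, which has also been run twice on one diyne. Both rings close in the same mode, by 6π-electrocyclic closure of the dienylketene. No stereocentre is formed, and the two propargylic centres of 6 and the E-olefins of the side chains are spectators under these neutral conditions. The step needs the regiochemistry in which the branched alkyne substituent ends next to the CO-derived C1, which the steric preference of terminal alkynes secures, and it needs the alkynes to react in preference to the trisubstituted alkenes, which are inert towards the carbene at this temperature. An excess of 14 and the two-carbon tether between the alkynes, too short for an intramolecular second alkyne insertion, should favour two separate annulations.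

Step 9
Reactants: 16 meso-6,6'-[1,4-bis(tert-butyldimethylsilyloxy)butane-2,3-diyl]bis(2-geranyl-4-methoxyphenol)
Product: 17 meso-2,3-bis(3-geranyl-2,5-dimethoxyphenyl)-1,4-bis(tert-butyldimethylsilyloxy)butane
Conditions: MeI, Cs2CO3, DMF, rt, Ar
Reagents that add atoms: iodomethane, CI
Why: Williamson O-methylation of the hindered phenols blocks lactonisation onto the later ester groups and sets up the 1,4-dimethoxyarene that serves as the quinone precursor.

Step 10
Reactants: 17 meso-2,3-bis(3-geranyl-2,5-dimethoxyphenyl)-1,4-bis(tert-butyldimethylsilyloxy)butane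
Product: 18 meso-2,3-bis(3-geranyl-2,5-dimethoxyphenyl)butane-1,4-diol
Conditions: Bu4NF, THF, 0 °C → rt
Reagents that add atoms: none
Why: Fluoride cleavage of the primary silyl ethers is driven by Si–F bond formation and leaves aryl methyl ethers, alkenes and the benzylic stereocentres alone.

Step 11
Reactants: 18 meso-2,3-bis(3-geranyl-2,5-dimethoxyphenyl)butane-1,4-diol
Product: 20 meso-2,3-bis(3-geranyl-2,5-dimethoxyphenyl)butanedial, via bis(alkoxysulfonium) dichloride 19 (not isolated)
Conditions: (COCl)2, DMSO, CH2Cl2, −78 °C; then iPr2NEt, −78 → −40 °C; cold pH 7 buffer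
Reagents that add atoms: none
Why: In this Swern oxidation both hydroxyls are converted into the alkoxysulfonium salt before any base is present, so no free hydroxyl is left to form a lactol (and then a lactone) with the first aldehyde, and the hindered base at low temperature limits enolisation of the α-aryl aldehydes.

Step 12
Reactants: 20 meso-2,3-bis(3-geranyl-2,5-dimethoxyphenyl)butanedial
Product: 21 meso-2,3-bis(3-geranyl-2,5-dimethoxyphenyl)butanedioic acid
Conditions: NaClO2, NaH2PO4, 2-methyl-2-butene (large excess), t-BuOH/THF/H2O, 0 °C → rt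
Reagents that add atoms: sodium chlorite, [Na+].[O-]Cl=O
Why: The Pinnick oxidation converts aldehydes into acids at about pH 4 without enolisation, and the excess 2-methyl-2-butene traps HOCl before it can attack the geranyl olefins or the electron-rich rings.

Step 13
Reactants: 21 meso-2,3-bis(3-geranyl-2,5-dimethoxyphenyl)butanedioic acid
Product: 22 dimethyl meso-2,3-bis(3-geranyl-2,5-dimethoxyphenyl)butanedioate
Conditions: Me3SiCHN2, PhMe/MeOH, 0 °C → rt
Reagents that add atoms: (trimethylsilyl)diazomethane, C[Si](C)(C)C=[N+]=[N-]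
Why: Esterification with (trimethylsilyl)diazomethane in methanol is neutral and so avoids the basic conditions that could epimerise the α-aryl ester centres.

Step 14
Reactants: 22 dimethyl meso-2,3-bis(3-geranyl-2,5-dimethoxyphenyl)butanedioate
Product: 23 dimethyl (2R,3S)-2,3-bis(5-geranyl-3,6-dioxocyclohexa-1,4-dien-1-yl)butanedioate (CNP0183145.1)
Conditions: (NH4)2Ce(NO3)6 (5 equiv), MeCN/H2O, 0 °C, short contact time
Reagents that add atoms: water, O
Why: Oxidative demethylation of 1,4-dimethoxyarenes to 1,4-benzoquinones by this cerium salt (two one-electron oxidations per ring, water as oxygen source) is fast at 0 °C and known to spare prenyl-type chains and esters, and the acidic medium leaves the two stereocentres untouched.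

Compound list
1 | cis-cyclobut-3-ene-1,2-dicarboxylic anhydride (cis-3-oxabicyclo[3.2.0]hept-6-ene-2,4-dione, meso) | O=C1OC(=O)[C@@H]2C=C[C@H]12 | starting material
2 | cis-3,4-bis(hydroxymethyl)cyclobutene, [(1R,2S)-cyclobut-3-ene-1,2-diyl]dimethanol (meso) | OC[C@@H]1C=C[C@@H]1CO | intermediate
3 | cis-3,4-bis[(tert-butyldimethylsilyloxy)methyl]cyclobutene (meso) | CC(C)(C)[Si](C)(C)OC[C@@H]1C=C[C@@H]1CO[Si](C)(C)C(C)(C)C | intermediate
4 | ozonide of 3, cis-5,6-bis[(tert-butyldimethylsilyloxy)methyl]-2,3,7-trioxabicyclo[2.2.1]heptane (side chains cis to each other, exo/endo placement not defined) | CC(C)(C)[Si](C)(C)OC[C@H]1[C@@H](CO[Si](C)(C)C(C)(C)C)C2OOC1O2 | intermediate (not isolated)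
5 | meso-2,3-bis[(tert-butyldimethylsilyloxy)methyl]butanedial | CC(C)(C)[Si](C)(C)OC[C@H](C=O)[C@@H](CO[Si](C)(C)C(C)(C)C)C=O | intermediate
6 | meso-3,4-bis[(tert-butyldimethylsilyloxy)methyl]hexa-1,5-diyne | CC(C)(C)[Si](C)(C)OC[C@H](C#C)[C@@H](CO[Si](C)(C)C(C)(C)C)C#C | intermediate
7 | geranyl bromide, (2E)-1-bromo-3,7-dimethylocta-2,6-diene | CC(C)=CCC/C(C)=C/CBr | starting material
8 | (E)-5,9-dimethyldeca-4,8-dien-1-yne | C#CC/C=C(\C)CCC=C(C)C | intermediate
9 | chlorobis(η5-cyclopentadienyl)[(1E,4E)-5,9-dimethyldeca-1,4,8-trien-1-yl]zirconium | Cl[Zr](/C=C/C/C=C(\C)CCC=C(C)C)(C1C=CC=C1)C1C=CC=C1 | intermediate (not isolated)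
10 | (1E,4E)-1-iodo-5,9-dimethyldeca-1,4,8-triene | I/C=C/C/C=C(\C)CCC=C(C)C | intermediate
11 | chromium hexacarbonyl | O=C=[Cr](=C=O)(=C=O)(=C=O)(=C=O)=C=O | starting material
12 | (1E,4E)-5,9-dimethyldeca-1,4,8-trien-1-yllithium | [Li]/C=C/C/C=C(\C)CCC=C(C)C | intermediate (not isolated)
13 | lithium pentacarbonyl[(2E,5E)-6,10-dimethylundeca-2,5,9-trienoyl]chromate | [Li+].[O-]C(/C=C/C/C=C(\C)CCC=C(C)C)=[Cr](=C=O)(=C=O)(=C=O)(=C=O)=C=O | intermediate (not isolated)
14 | pentacarbonyl[(2E,5E)-1-methoxy-6,10-dimethylundeca-2,5,9-trien-1-ylidene]chromium | COC(/C=C/C/C=C(\C)CCC=C(C)C)=[Cr](=C=O)(=C=O)(=C=O)(=C=O)=C=O | intermediate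
15 | bis(tricarbonylchromium) complex of 16, one Cr(CO)3 η6-bound to each new ring | CC(C)(C)[Si](C)(C)OC[C@H](c1cc(OC)cc(C/C=C(\C)CCC=C(C)C)c1O)[C@@H](CO[Si](C)(C)C(C)(C)C)c1cc(OC)cc(C/C=C(\C)CCC=C(C)C)c1O.[Cr](=C=O)(=C=O)=C=O.[Cr](=C=O)(=C=O)=C=O | intermediate (not isolated)
16 | meso-6,6'-[1,4-bis(tert-butyldimethylsilyloxy)butane-2,3-diyl]bis{2-[(2E)-3,7-dimethylocta-2,6-dien-1-yl]-4-methoxyphenol} | CC(C)(C)[Si](C)(C)OC[C@H](c1cc(OC)cc(C/C=C(\C)CCC=C(C)C)c1O)[C@@H](CO[Si](C)(C)C(C)(C)C)c1cc(OC)cc(C/C=C(\C)CCC=C(C)C)c1O | intermediate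
17 | meso-2,3-bis{3-[(2E)-3,7-dimethylocta-2,6-dien-1-yl]-2,5-dimethoxyphenyl}-1,4-bis(tert-butyldimethylsilyloxy)butane | CC(C)(C)[Si](C)(C)OC[C@H](c1cc(OC)cc(C/C=C(\C)CCC=C(C)C)c1OC)[C@@H](CO[Si](C)(C)C(C)(C)C)c1cc(OC)cc(C/C=C(\C)CCC=C(C)C)c1OC | intermediate
18 | meso-2,3-bis{3-[(2E)-3,7-dimethylocta-2,6-dien-1-yl]-2,5-dimethoxyphenyl}butane-1,4-diol | OC[C@H](c1cc(OC)cc(C/C=C(\C)CCC=C(C)C)c1OC)[C@@H](CO)c1cc(OC)cc(C/C=C(\C)CCC=C(C)C)c1OC | intermediate
19 | {[meso-2,3-bis(3-geranyl-2,5-dimethoxyphenyl)butane-1,4-diyl]bis(oxy)}bis(dimethylsulfonium) dichloride | C[S+](C)OC[C@H](c1cc(OC)cc(C/C=C(\C)CCC=C(C)C)c1OC)[C@@H](CO[S+](C)C)c1cc(OC)cc(C/C=C(\C)CCC=C(C)C)c1OC.[Cl-].[Cl-] | intermediate (not isolated)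
20 | meso-2,3-bis{3-[(2E)-3,7-dimethylocta-2,6-dien-1-yl]-2,5-dimethoxyphenyl}butanedial | O=C[C@H](c1cc(OC)cc(C/C=C(\C)CCC=C(C)C)c1OC)[C@@H](C=O)c1cc(OC)cc(C/C=C(\C)CCC=C(C)C)c1OC | intermediate
21 | meso-2,3-bis{3-[(2E)-3,7-dimethylocta-2,6-dien-1-yl]-2,5-dimethoxyphenyl}butanedioic acid | OC(=O)[C@H](c1cc(OC)cc(C/C=C(\C)CCC=C(C)C)c1OC)[C@@H](C(=O)O)c1cc(OC)cc(C/C=C(\C)CCC=C(C)C)c1OC | intermediate
22 | dimethyl meso-2,3-bis{3-[(2E)-3,7-dimethylocta-2,6-dien-1-yl]-2,5-dimethoxyphenyl}butanedioate | COC(=O)[C@H](c1cc(OC)cc(C/C=C(\C)CCC=C(C)C)c1OC)[C@@H](C(=O)OC)c1cc(OC)cc(C/C=C(\C)CCC=C(C)C)c1OC | intermediate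
23 | dimethyl (2R,3S)-2,3-bis{5-[(2E)-3,7-dimethylocta-2,6-dien-1-yl]-3,6-dioxocyclohexa-1,4-dien-1-yl}butanedioate (meso; CNP0183145.1) | COC(=O)[C@H](C1=CC(=O)C=C(C/C=C(\C)CCC=C(C)C)C1=O)[C@@H](C(=O)OC)C1=CC(=O)C=C(C/C=C(\C)CCC=C(C)C)C1=O | target

Total step count: 14 (steps 1–4 to the diyne, 5–7 to the carbene complex, step 8 the key step, steps 9–14 the endgame).
Longest linear sequence: 11 steps (1 → 2 → 3 → 5 → 6 → 16 → 17 → 18 → 20 → 21 → 22 → 23).

Steps most likely to fail

Step 8. The second annulation may stall once the first bulky aryl group sits next to the remaining propargylic carbon, the diyne may be consumed by oligomerisation, or the skipped diene of the carbene may drift into conjugation before it reacts. Fallback: the central C–C bond is made last instead of first. Setting out from carbene 14, a single Dötz benzannulation with commercial 4-(tert-butyldimethylsilyloxy)but-1-yne (THF, 50 °C; then air) should give, through its tricarbonylchromium complex F1, 2-[2-(tert-butyldimethylsilyloxy)ethyl]-6-geranyl-4-methoxyphenol F2. O-Methylation (MeI, Cs2CO3, DMF) should give 1-[2-(tert-butyldimethylsilyloxy)ethyl]-3-geranyl-2,5-dimethoxybenzene F3, and Bu4NF then 2-(3-geranyl-2,5-dimethoxyphenyl)ethanol F4. Oxidation with TEMPO/PhI(OAc)2 in MeCN/H2O should give (3-geranyl-2,5-dimethoxyphenyl)acetic acid F5, and (trimethylsilyl)diazomethane its ester, methyl (3-geranyl-2,5-dimethoxyphenyl)acetate F6. Oxidative coupling of the lithium enolate of this ester (LiN(iPr)2, THF, −78 °C; then I2, 0.5 equiv) is expected to give the 2,3-diarylsuccinate as a mixture of meso 22 and the racemic (2S,3S)/(2R,3R) dimethyl 2,3-bis(3-geranyl-2,5-dimethoxyphenyl)butanedioate F7. The diastereomers would be separated by chromatography or crystallisation, and the route is rejoined at 22.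

Step 4. K2CO3 in methanol may epimerise the α-branched dialdehyde (loss of the meso relation) or trigger β-elimination of silanolate before both homologations are complete. Fallback: a base-free olefination followed by a low-temperature organolithium step (Corey–Fuchs sequence). Setting out from 5, CBr4/PPh3/Zn (CH2Cl2, rt) should give meso-1,1,6,6-tetrabromo-3,4-bis[(tert-butyldimethylsilyloxy)methyl]hexa-1,5-diene F8. n-BuLi (THF, −78 °C) then effects bromine–lithium exchange and 1,2-shift at both termini, and an NH4Cl quench returns to diyne 6.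

Step 14. The oxidant may attack the electron-rich trisubstituted olefins, may leave the hindered rings only partly demethylated, or a slow reaction may allow tautomerisation and epimerisation through the acidic benzylic hydrogens of the product. Fallback: a metal-free two-stage unmasking. Setting out from 22, anodic oxidation in methanol (Pt anode, LiClO4, NaHCO3, 0 °C, undivided cell) should give the bis(quinone bisketal) dimethyl meso-2,3-bis(5-geranyl-3,3,6,6-tetramethoxycyclohexa-1,4-dien-1-yl)butanedioate F9. Brief hydrolysis with aqueous acetic acid in acetone then gives 23.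

Further compounds
F1 | step 8 | tricarbonylchromium complex of F2 (Cr(CO)3 η6-bound to the new ring, not isolated) | CC(C)(C)[Si](C)(C)OCCc1cc(OC)cc(C/C=C(\C)CCC=C(C)C)c1O.[Cr](=C=O)(=C=O)=C=O
F2 | step 8 | 2-[2-(tert-butyldimethylsilyloxy)ethyl]-6-[(2E)-3,7-dimethylocta-2,6-dien-1-yl]-4-methoxyphenol | CC(C)(C)[Si](C)(C)OCCc1cc(OC)cc(C/C=C(\C)CCC=C(C)C)c1O
F3 | step 8 | 1-[2-(tert-butyldimethylsilyloxy)ethyl]-3-[(2E)-3,7-dimethylocta-2,6-dien-1-yl]-2,5-dimethoxybenzene | CC(C)(C)[Si](C)(C)OCCc1cc(OC)cc(C/C=C(\C)CCC=C(C)C)c1OC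
F4 | step 8 | 2-{3-[(2E)-3,7-dimethylocta-2,6-dien-1-yl]-2,5-dimethoxyphenyl}ethanol | OCCc1cc(OC)cc(C/C=C(\C)CCC=C(C)C)c1OC
F5 | step 8 | {3-[(2E)-3,7-dimethylocta-2,6-dien-1-yl]-2,5-dimethoxyphenyl}acetic acid | OC(=O)Cc1cc(OC)cc(C/C=C(\C)CCC=C(C)C)c1OC
F6 | step 8 | methyl {3-[(2E)-3,7-dimethylocta-2,6-dien-1-yl]-2,5-dimethoxyphenyl}acetate | COC(=O)Cc1cc(OC)cc(C/C=C(\C)CCC=C(C)C)c1OC
F7 | step 8 | dimethyl (2S,3S)-2,3-bis{3-[(2E)-3,7-dimethylocta-2,6-dien-1-yl]-2,5-dimethoxyphenyl}butanedioate (racemic, one enantiomer drawn) | COC(=O)[C@H](c1cc(OC)cc(C/C=C(\C)CCC=C(C)C)c1OC)[C@H](C(=O)OC)c1cc(OC)cc(C/C=C(\C)CCC=C(C)C)c1OC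
F8 | step 4 | meso-1,1,6,6-tetrabromo-3,4-bis[(tert-butyldimethylsilyloxy)methyl]hexa-1,5-diene | CC(C)(C)[Si](C)(C)OC[C@H](C=C(Br)Br)[C@@H](CO[Si](C)(C)C(C)(C)C)C=C(Br)Br
F9 | step 14 | dimethyl meso-2,3-bis{5-[(2E)-3,7-dimethylocta-2,6-dien-1-yl]-3,3,6,6-tetramethoxycyclohexa-1,4-dien-1-yl}butanedioate | COC(=O)[C@H](C1=CC(OC)(OC)C=C(C/C=C(\C)CCC=C(C)C)C1(OC)OC)[C@@H](C(=O)OC)C1=CC(OC)(OC)C=C(C/C=C(\C)CCC=C(C)C)C1(OC)OC
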